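All runs stem from a simulated flask with made-up constants.

I have no rate constants for this chemistry, so the alder run has to stand in for them, and what it can lend the new flask is a ratio rather than a rate.

- alder: substrate 1.5 M; reagent 0.82 M; run made earlier
- flask: substrate 1.5 M; reagent 1.65 M; time 20 h

alder run (percent of the substrate charged)

| time / h | side product A / % | target / % |
|---|---|---|
| 2.00 | 3.1 | 1.9 |
| 6.00 | 12.1 | 5.5 |
| 10.0 | 20.5 | 6.5 |
| 15.0 | 26.5 | 6.7 |

(each reading ± 0.5 percentage points)

- share of side product A in side product A plus target at 30 min
- share of side product A in side product A plus target at 3.0 h
- share of side product A in side product A plus target at 20 h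
- which of side product A and target there is more of at 20 h



Two numbers in the alder run look contradictory. Between 10.0 h and 15.0 h the target gains 0.2 percentage points, less than the 6 points of side product A, so the target behaves as if reagent had fallen very low; yet at 15.0 h the two products together hold 0.498 M, which at one reagent each leaves 0.322 M of the 0.82 M charged unaccounted for. Both readings hold if reagent also leaves by a path that neither product shows, and then I need not reckon the whole reagent budget, just the part the target catches. I call the moles of target formed per mole of reagent charged the capture share, a yield counted on the reagent charged, and the last target reading of the alder run gives 12.3%, a read value, since that target reading carries a scatter of 0.5 points.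

I carry this share unchanged to the flask and assume the target has levelled by 20 h, which gives 13.5% of target. Extending the last alder slope of side product A to 20 h, and taking that estimate over to the flask, gives 32.5%, more than the target, so my estimated share for the flask at that time is 70.7%. I give no figure for the earlier times, since the capture share speaks of the end of a run.

The forecast says 36%, 45% and 70%, with side product A ahead, and of its scheme it says: "That suggests a shared intermediate".

The flask gives 25.0% at 30 min, 54.0% at 3.0 h and 73.2% at 20 h, with 39.3% of side product A against 14.4% of target. At that time it holds 0.315 M of homo dimer, each of which contains two reagent.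

    substrate → intermediate (k = 7.70 × 10⁻⁴ min⁻¹)
    reagent + intermediate → side product A (k = 0.00910 M⁻¹ min⁻¹)
    substrate + reagent → target (k = 2.70 × 10⁻⁴ M⁻¹ min⁻¹)
    substrate + intermediate → side product B (k = 6.40 × 10⁻⁴ M⁻¹ min⁻¹)
    2 substrate → self-condensation product (k = 9.80 × 10⁻⁷ M⁻¹ min⁻¹)
    2 reagent → homo dimer (k = 4.50 × 10⁻⁴ M⁻¹ min⁻¹)

The capture share of the flask at 20 h comes to 13.1%, against 12.3% read from alder. Carried to the neighbour flask with 0.41 M of reagent, 12.3% gives 3.35% of target, and that flask holds 3.78% at 20.0 h.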